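**Plan**
- Retrosynthesis: remove the two aryl formyl groups, then cut C1′–aryl and C1′–CH2 (isobutyl), leaving an aldehyde carbon on C1. Cut the C4–CH3 bond (C4 ketone) and the C11–O bond (isopropenyl). Last, cut C1–C10 and C2–C3 of ring A.
- Enabling feature: the oxygen-bearing C4 and C1 (which carries the carbonyl-derived C1′) are 1,4-related across ring A, and C5–C10 is shared with ring B. At the ketone/acyl oxidation level, ring A is therefore the [4+2] adduct of a 2-alkoxydiene (C3=C4(OEt)–C5=C10, built on ring B) and an acryloyl dienophile (C1=C2).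
- Forward order: ring B comes from (S)-carvone. Ring A is closed by the cycloaddition and is the only ring formed in the route. The arene is attached afterwards as an aryllithium and formylated last.
- Stereochemistry: C7 comes from carvone. C1 is set by an oxazolidinone auxiliary and C10 by the endo topology. C5 is set by ketone equilibration and C4 by equatorial methyl addition. C1′ is set by A1,3-controlled capture of a benzylic cation.

Key step: step 4

Remark on numbering: eudesmane numbering is used (ring A = C1–C2–C3–C4–C5–C10, ring B = C5–C6–C7–C8–C9–C10, C1′ = benzylic carbon). "cis/trans" always refers to the C10 methyl group, and the absolute configuration is that of the SMILES strings.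
Assumption: the target SMILES is read as a trans-decalin in which the C1 side chain is trans to the C10 methyl (axial) and the C4 hydroxyl is cis to it; 1,3,5-tris(benzyloxy)benzene is taken as purchasable.

**Step 1**
Reactants: 1 (S)-(+)-carvone
Product: 3 (5S)-2-methyl-5-(prop-1-en-2-yl)cyclohex-1-en-1-yl trifluoromethanesulfonate, via lithium enolate 2 (not isolated)
Conditions: LiBH(s-Bu)3 (L-Selectride), THF, −78 °C; then PhNTf2, −78 °C → rt
Reagents that add atoms: N-phenyl-bis(trifluoromethanesulfonimide), O=S(=O)(N(c1ccccc1)S(=O)(=O)C(F)(F)F)C(F)(F)F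
Why: Conjugate hydride delivery to the enone gives the tetrasubstituted lithium enolate regiospecifically, and PhNTf2 O-sulfonylates it (1,4-reduction/enolate triflation); the C7 stereocentre of carvone is untouched.

**Step 2**
Reactants: 3 enol triflate; 4 tributyl(1-ethoxyvinyl)stannane
Product: 5 (5S)-1-(1-ethoxyvinyl)-2-methyl-5-(prop-1-en-2-yl)cyclohex-1-ene (2-ethoxydiene C3=C4(OEt)–C5=C10)
Conditions: Pd(PPh3)4 (cat., zerovalent palladium), LiCl, THF, 65 °C; purification on Et3N-deactivated silica
Reagents that add atoms: none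
Why: Stille coupling of the alkenyl triflate with the α-ethoxyvinylstannane gives the acid-sensitive 2-ethoxy-1,3-diene with the ring double bond fixed at C5=C10.

**Step 3**
Reactants: 6 (S)-4-benzyl-1,3-oxazolidin-2-one; 7 acryloyl chloride
Product: 9 (S)-3-acryloyl-4-benzyl-1,3-oxazolidin-2-one, via lithium oxazolidinide 8 (not isolated)
Conditions: n-BuLi, THF, −78 °C; then acryloyl chloride, −78 → 0 °C
Reagents that add atoms: none
Why: N-acylation of the lithiated oxazolidinone at low temperature is the standard preparation of the chiral acrylimide dienophile.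

**Step 4**
Reactants: 5 ethoxydiene; 9 acrylimide
Product: 10 (S)-4-benzyl-3-{[4-ethoxy-10-methyl-7-(prop-1-en-2-yl)-Δ4(5)-octalin-1-yl]carbonyl}-1,3-oxazolidin-2-one (C1 acyl trans to the C10 methyl, C7 isopropenyl cis to the C10 methyl)
Conditions: Et2AlCl (1.4 equiv), CH2Cl2, −78 °C; Et3N then aq. NaHCO3 quench
Reagents that add atoms: none
Why: The Et2AlCl-chelated s-cis acrylimide is a cationic, very reactive dienophile that adds to the electron-rich 2-ethoxydiene in a strongly asynchronous Diels–Alder reaction in which C2–C3 bonding leads (a stepwise Mukaiyama–Michael/Michael path would converge on the same product); the closest known reaction type is the Lewis-acid-promoted cycloaddition of oxazolidinone acrylimides with 2-alkoxy- and 2-silyloxy-1,3-dienes. Ring A is closed by an intermolecular (4+2) annulation onto the C5=C10 double bond of ring B, forming C2–C3 and C1–C10 and leaving the C4=C5 enol ether as a masked ketone. C1 is controlled by the auxiliary, whose 4-benzyl group shields one face of the chelated acrylimide so that C10 bonds to the opposite face, in the same sense as in the known additions of this acrylimide to simple dienes. C10 is controlled by the endo transition state, in which the acyl group lies under C4–C5 and therefore ends trans to the inside C10 methyl and cis to C9; this also fixes which face of the diene reacts and hence the relation to C7. The step needs para regioselectivity, which the ethoxy group on C4 secures by making C3 the nucleophilic terminus, and chemoselectivity over the isopropenyl group, which is far less nucleophilic at −78 °C. It also needs endo and facial selectivity from the chelate against a modest inherent preference of the cyclohexene for attack cis to the isopropenyl group, so the auxiliary has to dominate.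

**Step 5**
Reactants: 10 cycloadduct
Product: 11 [4-ethoxy-10-methyl-7-(prop-1-en-2-yl)-Δ4(5)-octalin-1-yl]methanol (CH2OH trans, isopropenyl cis to the C10 methyl)
Conditions: LiBH4, H2O (1 equiv), Et2O/THF, 0 °C
Reagents that add atoms: none
Why: Reductive cleavage of the N-acyl oxazolidinone at the exocyclic carbonyl gives the primary alcohol and returns the auxiliary; the enol ether is inert to hydride and keeps C4 masked, and C1 is no longer epimerisable.

**Step 6**
Reactants: 11 enol ether alcohol
Product: 13 trans-fused 1-(hydroxymethyl)-10-methyl-7-(prop-1-en-2-yl)decalin-4-one (H-5 trans, CH2OH trans, isopropenyl cis to the C10 methyl), via C5-epimeric ketone 12 (not isolated)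
Conditions: 0.5 M HCl, THF–H2O, 0 °C → rt; then NaOMe, MeOH, rt
Reagents that add atoms: water, O
Why: Acid hydrolysis of the enol ether unveils the C4 ketone, and methoxide equilibration through the C4/C5 enolate (C5 is the only epimerisable centre) should settle on the trans-fused decalone with H-5 anti to the axial C10 methyl, ring B being anchored by the equatorial C7 group while the C1 substituent is still small (thermodynamic ring-fusion control).

**Step 7**
Reactants: 13 trans keto alcohol
Product: 14 1-(hydroxymethyl)-4,10-dimethyl-7-(prop-1-en-2-yl)decalin-4-ol (4-OH axial and cis to the C10 methyl, 4-CH3 equatorial)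
Conditions: MeMgBr (excess), LaCl3·2LiCl, THF, −20 → 0 °C
Reagents that add atoms: methylmagnesium bromide, C[Mg]Br
Why: Grignard 1,2-addition occurs from the equatorial side because the axial face of C4 is blocked by the syn-axial C10 methyl, giving the tertiary alcohol with the axial hydroxyl cis to the C10 methyl; the lanthanum salt suppresses enolisation.

**Step 8**
Reactants: 14 diol
Product: 15 1-(hydroxymethyl)-7-(2-hydroxypropan-2-yl)-4,10-dimethyldecalin-4-ol (triol)
Conditions: Co(acac)2 (cat.), PhSiH3, O2 (1 atm), THF/i-PrOH, rt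
Reagents that add atoms: dioxygen, O=O
Why: Mukaiyama hydration (cobalt-hydride hydrogen-atom transfer to the only alkene, trapping of the tertiary radical by O2 and reduction by the silane) converts the isopropenyl group into the tertiary carbinol without touching any stereocentre.

**Step 9**
Reactants: 15 triol
Product: 16 4-hydroxy-7-(2-hydroxypropan-2-yl)-4,10-dimethyldecalin-1-carbaldehyde (CHO trans to the C10 methyl)
Conditions: TEMPO (cat.), PhI(OAc)2, CH2Cl2, rt; used directly
Reagents that add atoms: none
Why: Oxoammonium oxidation is specific for the primary alcohol, the two tertiary alcohols being inert; the aldehyde is trans to the C4 hydroxyl, so no lactol can form, and the near-neutral conditions should not epimerise C1.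

**Step 10**
Reactants: 17 1,3,5-tris(benzyloxy)benzene
Product: 18 2-bromo-1,3,5-tris(benzyloxy)benzene
Conditions: NBS (1.0 equiv), MeCN, 0 °C
Reagents that add atoms: N-bromosuccinimide, O=C1CCC(=O)N1Br
Why: Electrophilic bromination of the strongly activated arene stops at the monobromide with one equivalent of NBS, the three free positions being equivalent.

**Step 11**
Reactants: 18 aryl bromide; 16 aldehyde
Product: 20 [2,4,6-tris(benzyloxy)phenyl][4-hydroxy-7-(2-hydroxypropan-2-yl)-4,10-dimethyldecalin-1-yl]methanol (mixture of epimers at C1′), via aryllithium 19 (not isolated)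
Conditions: 18, n-BuLi, THF, −78 °C (3.3 equiv of 19); then 16, −78 → −40 °C
Reagents that add atoms: none
Why: Bromine–lithium exchange gives the di-ortho-alkoxy aryllithium, which adds to the aldehyde at low temperature (two further equivalents are consumed by the tertiary hydroxyl groups); the C1′ epimer mixture is of no consequence because C1′ becomes planar in the next step.

**Step 12**
Reactants: 20 benzylic alcohol; 21 trimethyl(2-methylallyl)silane
Product: 22 (1′S)-1-[1-(2,4,6-tris(benzyloxy)phenyl)-3-methylbut-3-enyl]-7-(2-hydroxypropan-2-yl)-4,10-dimethyldecalin-4-ol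
Conditions: Bi(OTf)3 (cat.), 21 (excess), CH2Cl2/MeNO2, −40 → 0 °C; Et3N quench
Reagents that add atoms: none
Why: This is a Bi(OTf)3-catalysed SN1 substitution (Hosomi–Sakurai-type allylation of a stabilised benzylic cation) in which the 2,4,6-tris(benzyloxy)benzyl cation adopts the conformer with C1–H in the cation plane toward an ortho-benzyloxy group (minimal A1,3 strain), so the allylsilane attacks the face flanked by C2 and anti to the quaternary C10, which should give the (1′S) configuration, while the two tertiary alcohols, far harder to ionise, should survive at low temperature.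

**Step 13**
Reactants: 22 methallyl tribenzyl ether
Product: 23 2-{(1S)-1-[4-hydroxy-7-(2-hydroxypropan-2-yl)-4,10-dimethyldecalin-1-yl]-3-methylbutyl}benzene-1,3,5-triol
Conditions: H2 (1 atm), Pd/C, EtOAc/MeOH, rt
Reagents that add atoms: none
Why: Heterogeneous hydrogenation saturates the 1,1-disubstituted alkene to the isobutyl group and hydrogenolyses the three benzyl ethers in one neutral operation that the tertiary alcohols tolerate.

**Step 14**
Reactants: 23 alkylphloroglucinol
Product: 25 target, 5-{(1S)-1-[(1S,4R,4aS,6S,8aR)-4-hydroxy-6-(2-hydroxypropan-2-yl)-4,8a-dimethyldecahydronaphthalen-1-yl]-3-methylbutyl}-2,4,6-trihydroxybenzene-1,3-dicarbaldehyde, via bis-aldimine 24 (not isolated)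
Conditions: formamidine acetate (excess), Ac2O, THF, 45 °C; then 1 M HCl aq., rt
Reagents that add atoms: formamidine acetate, NC=N.CC(=O)O; water, O
Why: Twofold electrophilic formylation of the highly nucleophilic phloroglucinol at its two free positions by acetic-anhydride-activated formamidine (a mild, Lewis-acid-free formylation of phloroglucinols), followed by hydrolysis of the aldimines with dilute acid, should leave the two tertiary alcohols intact.

**Compound list**
1 | (S)-(+)-carvone, (5S)-2-methyl-5-(prop-1-en-2-yl)cyclohex-2-en-1-one | O=C1C[C@@H](C(C)=C)CC=C1C | starting material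
2 | lithium (5S)-2-methyl-5-(prop-1-en-2-yl)cyclohex-1-en-1-olate | CC1=C([O-])C[C@@H](C(C)=C)CC1.[Li+] | intermediate
3 | (5S)-2-methyl-5-(prop-1-en-2-yl)cyclohex-1-en-1-yl trifluoromethanesulfonate | CC1=C(OS(=O)(=O)C(F)(F)F)C[C@@H](C(C)=C)CC1 | intermediate
4 | tributyl(1-ethoxyvinyl)stannane | CCCC[Sn](CCCC)(CCCC)C(=C)OCC | starting material
5 | (5S)-1-(1-ethoxyvinyl)-2-methyl-5-(prop-1-en-2-yl)cyclohex-1-ene | CC1=C(C(=C)OCC)C[C@@H](C(C)=C)CC1 | intermediate
6 | (S)-4-benzyl-1,3-oxazolidin-2-one | O=C1N[C@@H](Cc2ccccc2)CO1 | starting material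
7 | acryloyl chloride | C=CC(Cl)=O | starting material
8 | lithium salt of (S)-4-benzyl-1,3-oxazolidin-2-one (N-lithiated) | [Li+].O=C1[N-][C@@H](Cc2ccccc2)CO1 | intermediate
9 | (S)-3-acryloyl-4-benzyl-1,3-oxazolidin-2-one | C=CC(=O)N1C(=O)OC[C@@H]1Cc1ccccc1 | intermediate
10 | cycloadduct: N-acyl oxazolidinone on C1 of 4-ethoxy-10-methyl-7-isopropenyl-Δ4(5)-octalin (C1 acyl trans, C7 isopropenyl cis to the C10 methyl) | O=C(N1C(=O)OC[C@@H]1Cc1ccccc1)[C@@H]1CCC(OCC)=C2C[C@@H](C(C)=C)CC[C@]12C | intermediate
11 | [4-ethoxy-10-methyl-7-(prop-1-en-2-yl)-Δ4(5)-octalin-1-yl]methanol (CH2OH trans, isopropenyl cis to the C10 methyl) | OC[C@@H]1CCC(OCC)=C2C[C@@H](C(C)=C)CC[C@]12C | intermediate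
12 | 1-(hydroxymethyl)-10-methyl-7-(prop-1-en-2-yl)decalin-4-one, mixture of C5 epimers | OC[C@@H]1CCC(=O)C2C[C@@H](C(C)=C)CC[C@]12C | intermediate
13 | trans-fused 1-(hydroxymethyl)-10-methyl-7-(prop-1-en-2-yl)decalin-4-one (H-5 trans, CH2OH trans, isopropenyl cis to the C10 methyl) | OC[C@@H]1CCC(=O)[C@H]2C[C@@H](C(C)=C)CC[C@]12C | intermediate
14 | 1-(hydroxymethyl)-4,10-dimethyl-7-(prop-1-en-2-yl)-trans-decalin-4-ol (4-OH cis to the C10 methyl) | OC[C@@H]1CC[C@@](C)(O)[C@H]2C[C@@H](C(C)=C)CC[C@]12C | intermediate
15 | 1-(hydroxymethyl)-7-(2-hydroxypropan-2-yl)-4,10-dimethyl-trans-decalin-4-ol | OC[C@@H]1CC[C@@](C)(O)[C@H]2C[C@@H](C(C)(C)O)CC[C@]12C | intermediate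
16 | 4-hydroxy-7-(2-hydroxypropan-2-yl)-4,10-dimethyl-trans-decalin-1-carbaldehyde (CHO trans to the C10 methyl) | O=C[C@@H]1CC[C@@](C)(O)[C@H]2C[C@@H](C(C)(C)O)CC[C@]12C | intermediate
17 | 1,3,5-tris(benzyloxy)benzene | c1ccccc1COc1cc(OCc2ccccc2)cc(OCc2ccccc2)c1 | starting material
18 | 2-bromo-1,3,5-tris(benzyloxy)benzene | Brc1c(OCc2ccccc2)cc(OCc2ccccc2)cc1OCc1ccccc1 | intermediate
19 | 2,4,6-tris(benzyloxy)phenyllithium | [Li]c1c(OCc2ccccc2)cc(OCc2ccccc2)cc1OCc1ccccc1 | intermediate
20 | [2,4,6-tris(benzyloxy)phenyl](decalin-1-yl)methanol, decalin as in 15, epimer mixture at C1′ | OC(c1c(OCc2ccccc2)cc(OCc2ccccc2)cc1OCc1ccccc1)[C@@H]1CC[C@@](C)(O)[C@H]2C[C@@H](C(C)(C)O)CC[C@]12C | intermediate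
21 | trimethyl(2-methylallyl)silane | CC(=C)C[Si](C)(C)C | starting material
22 | (1′S)-1-[1-(2,4,6-tris(benzyloxy)phenyl)-3-methylbut-3-enyl]-7-(2-hydroxypropan-2-yl)-4,10-dimethyl-trans-decalin-4-ol | C=C(C)C[C@H](c1c(OCc2ccccc2)cc(OCc2ccccc2)cc1OCc1ccccc1)[C@@H]1CC[C@@](C)(O)[C@H]2C[C@@H](C(C)(C)O)CC[C@]12C | intermediate
23 | 2-{(1S)-1-[4-hydroxy-7-(2-hydroxypropan-2-yl)-4,10-dimethyl-trans-decalin-1-yl]-3-methylbutyl}benzene-1,3,5-triol | CC(C)C[C@H](c1c(O)cc(O)cc1O)[C@@H]1CC[C@@](C)(O)[C@H]2C[C@@H](C(C)(C)O)CC[C@]12C | intermediate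
24 | bis-aldimine of the target (two CH=NH groups in place of the formyl groups) | CC(C)C[C@H](c1c(O)c(C=N)c(O)c(C=N)c1O)[C@@H]1CC[C@@](C)(O)[C@H]2C[C@@H](C(C)(C)O)CC[C@]12C | intermediate
25 | CNP0409870.3, 5-{(1S)-1-[(1S,4R,4aS,6S,8aR)-4-hydroxy-6-(2-hydroxypropan-2-yl)-4,8a-dimethyldecahydronaphthalen-1-yl]-3-methylbutyl}-2,4,6-trihydroxybenzene-1,3-dicarbaldehyde | CC(C)C[C@H](c1c(O)c(C=O)c(O)c(C=O)c1O)[C@@H]1CC[C@@](C)(O)[C@H]2C[C@@H](C(C)(C)O)CC[C@]12C | target

**Totals**
Total step count: 14. Longest linear sequence: 12 steps (steps 1, 2, 4–9, 11–14, from carvone).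

**Steps most likely to fail**

Step 4 (key cycloaddition). The tetrasubstituted C10 terminus may react too slowly, the enol ether diene may be destroyed by the stoichiometric Lewis acid, or endo/facial selectivity may erode because the auxiliary works against the ring-B preference. The fallback replaces the Lewis-acid cycloaddition by an anionic double Michael annulation. It sets out from 5, which is hydrolysed with wet oxalic acid to 1-[(5S)-2-methyl-5-(prop-1-en-2-yl)cyclohex-1-en-1-yl]ethanone F1. Kinetic deprotonation of F1 at the acetyl methyl group (LiN(i-Pr)2, THF, −78 °C) gives the cross-conjugated dienolate, which adds to 9; the resulting chelated imide enolate closes ring A by intramolecular Michael addition to C10, under the same auxiliary control at C1. Trapping the final C4 enolate with TBSCl gives the silyl enol ether imide F2, and LiBH4 then gives the silyl enol ether alcohol F3. F3 comes back to the route at 13 under the conditions of step 6.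

Step 12 (C1′). Facial selectivity in the capture of the benzylic cation may be low or inverted, with ionisation of the tertiary alcohols as a side reaction. The fallback reverses the order in which the two C1′ substituents are introduced, which inverts the configuration obtained for a given facial preference. It sets out from 20, which is oxidised (DMP, NaHCO3, CH2Cl2) to the aryl ketone F4. Addition of CH2=C(CH3)CH2MgCl (excess, THF, 0 °C) gives the tertiary benzylic carbinol F5. Ionic deoxygenation (Et3SiH, BF3·OEt2, CH2Cl2, −78 °C), in which hydride now takes the place of the carbon nucleophile, returns to the route at 22.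

Step 6 (ring fusion). The equilibrium may not sufficiently favour the trans-decalone, giving cis-fused or mixed material. The fallback sets C5 by radical hydrogen-atom transfer after C4 is methylated. It sets out from 11, which with PhSeCl (CH2Cl2, −78 °C; aq. NaHCO3) gives the C5-phenylselanyl ketone F6. Oxidation (H2O2, pyridine) and syn-elimination give the C5=C6 enone F7; only C6 carries a β-hydrogen. MeMgBr adds to C4 from the face opposite the C10 methyl to give the allylic tertiary alcohol F8. Co(acac)2/PhSiH3/O2 hydrates the more reactive isopropenyl group to give F9. MHAT hydrogenation (Mn(dpm)3, PhSiH3, t-BuOOH, i-PrOH) then delivers hydrogen to the tertiary C5 radical on the face opposite the C10 methyl and returns to the route at 15.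

**Further compounds**
F1 | step 4 | 1-[(5S)-2-methyl-5-(prop-1-en-2-yl)cyclohex-1-en-1-yl]ethanone | CC1=C(C(C)=O)C[C@@H](C(C)=C)CC1
F2 | step 4 | silyl enol ether imide (as 10 with OSi(CH3)2C(CH3)3 in place of OEt on C4) | O=C(N1C(=O)OC[C@@H]1Cc1ccccc1)[C@@H]1CCC(O[Si](C)(C)C(C)(C)C)=C2C[C@@H](C(C)=C)CC[C@]12C
F3 | step 4 | silyl enol ether alcohol (as 11 with OSi(CH3)2C(CH3)3 in place of OEt on C4) | OC[C@@H]1CCC(O[Si](C)(C)C(C)(C)C)=C2C[C@@H](C(C)=C)CC[C@]12C
F4 | step 12 | [2,4,6-tris(benzyloxy)phenyl] ketone on C1 of the decalin of 15 | O=C(c1c(OCc2ccccc2)cc(OCc2ccccc2)cc1OCc1ccccc1)[C@@H]1CC[C@@](C)(O)[C@H]2C[C@@H](C(C)(C)O)CC[C@]12C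
F5 | step 12 | tertiary benzylic carbinol bearing the 2-methylallyl group, epimer mixture at C1′ | C=C(C)CC(O)(c1c(OCc2ccccc2)cc(OCc2ccccc2)cc1OCc1ccccc1)[C@@H]1CC[C@@](C)(O)[C@H]2C[C@@H](C(C)(C)O)CC[C@]12C
F6 | step 6 | 1-(hydroxymethyl)-10-methyl-5-(phenylselanyl)-7-(prop-1-en-2-yl)decalin-4-one | OC[C@@H]1CCC(=O)C2([Se]c3ccccc3)C[C@@H](C(C)=C)CC[C@]12C
F7 | step 6 | 1-(hydroxymethyl)-10-methyl-7-(prop-1-en-2-yl)-Δ5(6)-octalin-4-one | OC[C@@H]1CCC(=O)C2=C[C@@H](C(C)=C)CC[C@]12C
F8 | step 6 | 1-(hydroxymethyl)-4,10-dimethyl-7-(prop-1-en-2-yl)-Δ5(6)-octalin-4-ol (4-OH cis to the C10 methyl) | OC[C@@H]1CC[C@@](C)(O)C2=C[C@@H](C(C)=C)CC[C@]12C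
F9 | step 6 | 1-(hydroxymethyl)-7-(2-hydroxypropan-2-yl)-4,10-dimethyl-Δ5(6)-octalin-4-ol | OC[C@@H]1CC[C@@](C)(O)C2=C[C@@H](C(C)(C)O)CC[C@]12C
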